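The route rests on cutting ring A of flavanone unit 1 at its two neighbouring carbons C8a and C4a, that is at the aryl–O1 bond and the aryl–C4(carbonyl) bond. In the key step a fluoride-generated 3,5-dimethoxybenzyne takes up the hydroxyl oxygen and the ester carbonyl of an enantiopure (S)-β-hydroxy ester in one operation and so closes the pyranone ring with C2 already in place. The methoxy group beside the triple bond (the future C5 oxygen) decides which end receives oxygen. The precursor is acyclic: an ethyl (S)-3-aryl-3-hydroxypropanoate that carries the diaryl ether and a chromone, the latent flavanone unit 2, which is arylated asymmetrically afterwards.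

Key step: step 8

Remark: the target is read as (2S,2''S); unprimed locants belong to flavanone unit 1 (left in the SMILES), doubly primed locants to unit 2, triply primed locants to its 4-hydroxyphenyl ring.

Step 1
Reactants: 1 2,6-dimethoxybenzene-1,4-diol (2,6-dimethoxyhydroquinone)
Product: 2 1-(3,6-dihydroxy-2,4-dimethoxyphenyl)ethanone
Conditions: BF3·OEt2, AcOH, 90 °C; aq. NaOAc work-up
Reagents that add atoms: acetic acid, CC(=O)O
Why: Friedel–Crafts C-acetylation (Nencki type) of an electron-rich hydroquinone: the two free ring positions of 1 are equivalent and each lies ortho to the unhindered hydroxyl, so only one hydroxyacetophenone can form.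

Step 2
Reactants: 2 1-(3,6-dihydroxy-2,4-dimethoxyphenyl)ethanone; 3 4-fluorobenzaldehyde
Product: 4 4-(3-acetyl-4-hydroxy-2,6-dimethoxyphenoxy)benzaldehyde
Conditions: K2CO3, DMF, 90 °C
Reagents that add atoms: none
Why: Nucleophilic aromatic substitution (SNAr) on the formyl-activated aryl fluoride: the 6-OH of 2 is held in a hydrogen bond to the acetyl group and its phenoxide is delocalised into the ketone, so the electron-rich 3-phenoxide between the two methoxy groups is the oxygen that should attack.

Step 3
Reactants: 4 4-(3-acetyl-4-hydroxy-2,6-dimethoxyphenoxy)benzaldehyde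
Product: 6 4-[(5,7-dimethoxy-4-oxo-4H-chromen-6-yl)oxy]benzaldehyde, via enaminone 5 (not isolated)
Conditions: Me2NCH(OMe)2, toluene, 100 °C; then conc. HCl, CH2Cl2, 40 °C
Reagents that add atoms: N,N-dimethylformamide dimethyl acetal, COC(OC)N(C)C
Why: Enaminone route to chromones: the methyl ketone condenses with the formamide acetal, then acid promotes attack of the ortho hydroxyl on the enaminone carbon with loss of dimethylamine, while the non-enolisable aldehyde is inert to both reagents.

Step 4
Reactants: 6 4-[(5,7-dimethoxy-4-oxo-4H-chromen-6-yl)oxy]benzaldehyde; 7 ethyl diazoacetate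
Product: 8 ethyl 3-{4-[(5,7-dimethoxy-4-oxo-4H-chromen-6-yl)oxy]phenyl}-3-oxopropanoate
Conditions: NbCl5 (5 mol%), CH2Cl2, rt
Reagents that add atoms: none
Why: Roskamp homologation: Lewis-acid-activated addition of the diazo ester to the aldehyde and 1,2-hydride shift with loss of nitrogen should give the β-keto ester directly, and the chromone carbonyl (a vinylogous ester) is too weak an electrophile to compete.

Step 5
Reactants: 8 ethyl 3-{4-[(5,7-dimethoxy-4-oxo-4H-chromen-6-yl)oxy]phenyl}-3-oxopropanoate
Product: 9 ethyl (3S)-3-{4-[(5,7-dimethoxy-4-oxo-4H-chromen-6-yl)oxy]phenyl}-3-hydroxypropanoate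
Conditions: RuCl2[(R)-BINAP] (1 mol%), H2 (10 atm), EtOH, 50 °C
Reagents that add atoms: none
Why: Noyori asymmetric hydrogenation: only the chelating β-keto ester is reduced by the BINAP–ruthenium dichloride catalyst, and the (R)-ligand delivers hydrogen to the ketone face that gives the (S)-3-aryl-3-hydroxy ester (the established sense for aroylacetates), which sets the future C2.

Step 6
Reactants: 10 3,5-dimethoxyphenol
Product: 11 2-bromo-3,5-dimethoxyphenol
Conditions: NBS, CH2Cl2, −78 °C to rt
Reagents that add atoms: N-bromosuccinimide, O=C1CCC(=O)N1Br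
Why: Electrophilic aromatic bromination: at low temperature NBS should brominate the activated position ortho to the free hydroxyl (either ortho position gives the same product), and any para isomer is removed by chromatography.

Step 7
Reactants: 11 2-bromo-3,5-dimethoxyphenol
Product: 14 3,5-dimethoxy-2-(trimethylsilyl)phenyl trifluoromethanesulfonate, via silyl ether 12 (not isolated), via lithium phenoxide 13 (not isolated)
Conditions: (Me3Si)2NH, THF, 70 °C, evaporate; n-BuLi, THF, −78 °C; then Tf2O, −78 °C to rt
Reagents that add atoms: hexamethyldisilazane, C[Si](C)(C)N[Si](C)(C)C; trifluoromethanesulfonic anhydride, O=S(=O)(OS(=O)(=O)C(F)(F)F)C(F)(F)F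
Why: Standard route to an ortho-silylaryl triflate: O-silylation, bromine–lithium exchange, anionic 1,3-silyl shift from oxygen to carbon (retro-Brook rearrangement) and O-triflation of the resulting lithium phenoxide.

Step 8
Reactants: 9 ethyl (3S)-3-{4-[(5,7-dimethoxy-4-oxo-4H-chromen-6-yl)oxy]phenyl}-3-hydroxypropanoate; 14 3,5-dimethoxy-2-(trimethylsilyl)phenyl trifluoromethanesulfonate
Product: 17 (2S)-2-{4-[(5,7-dimethoxy-4-oxo-4H-chromen-6-yl)oxy]phenyl}-5,7-dimethoxy-2,3-dihydro-4H-chromen-4-one, via aryne 15 (not isolated), via aryl caesium adduct 16 (not isolated)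
Conditions: 14 (2 equiv), CsF (4 equiv), THF, 65 °C
Reagents that add atoms: none
Why: Proposed new method: fluoride removes the silyl group of 14 and expels triflate to give aryne 15; the fluoride-hydrogen-bonded hydroxyl of 9 adds through oxygen to the aryne carbon remote from the flanking methoxy group (the former triflate carbon), because the inductive effect of that methoxy group and the distortion of the aryne place the carbanion beside it, and the ortho aryl caesium 16 then attacks the ethyl ester carbonyl and expels ethoxide, which fixes O1 at C8a and the C4 carbonyl at C4a (the 5,7- and not the 6,8-dimethoxy pattern). The closest known reaction type is the aryne annulation of salicylate esters to xanthones, together with the insertion of arynes into the C–O bond of carboxylic acids and the N–C(O) bond of β-lactams; an aliphatic β-hydroxy ester as partner is the untested element. The pyranone ring of unit 1 is closed by intermolecular O-arylation followed by an intramolecular 6-exo-trig anionic acylation. No stereocentre is created: C2 comes from 9 with retention because its C–O bond is never broken. The step needs cyclisation to outrun protonation of 16 (non-acidic THF, six-membered transition state) and needs the alcohol to remain largely un-ionised so that retro-aldol cleavage and dehydration stay slow (CsF is a weak base and the ethoxide released is buffered by the hydrogen fluoride that takes the hydroxyl proton); the chromone offers no nucleophilic or acidic site.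

Step 9
Reactants: 17 (2S)-2-{4-[(5,7-dimethoxy-4-oxo-4H-chromen-6-yl)oxy]phenyl}-5,7-dimethoxy-2,3-dihydro-4H-chromen-4-one; 18 [4-(benzyloxy)phenyl]boronic acid
Product: 19 (2S)-2-[4-(benzyloxy)phenyl]-6-{4-[(2S)-5,7-dimethoxy-4-oxo-3,4-dihydro-2H-chromen-2-yl]phenoxy}-5,7-dimethoxy-2,3-dihydro-4H-chromen-4-one
Conditions: [Rh(OH)(cod)]2 (2.5 mol%; cod = 1,5-cyclooctadiene), (S)-6,6'-dimethoxy-2,2'-bis[bis(3,4,5-trifluorophenyl)phosphino]biphenyl (5.5 mol%), 18 (3 equiv), toluene/H2O, 30 °C
Reagents that add atoms: none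
Why: Hayashi–Miyaura rhodium-catalysed asymmetric 1,4-addition of an arylboronic acid to a chromone: the electron-poor (S)-biaryl bisphosphine allows a low temperature so that the rhodium enolate is protonated before it can ring-open, and it should direct the aryl group to the C2'' face that gives 2''S (assigned by analogy with the (S)-BINAP to (S)-3-arylcyclohexanone sense), independently of the remote C2 centre.

Step 10
Reactants: 19 (2S)-2-[4-(benzyloxy)phenyl]-6-{4-[(2S)-5,7-dimethoxy-4-oxo-3,4-dihydro-2H-chromen-2-yl]phenoxy}-5,7-dimethoxy-2,3-dihydro-4H-chromen-4-one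
Product: 20 7,7''-di-O-methyltetrahydrohinokiflavone
Conditions: BCl3 (6 equiv), C6HMe5 (3 equiv), CH2Cl2, −78 to 0 °C; aq. NaHCO3
Reagents that add atoms: none
Why: Chelation-controlled Lewis-acid dealkylation: BCl3 bound to each C4 carbonyl should cleave only the peri (C5 and C5'') methyl ethers and also removes the benzyl ether with pentamethylbenzene as cation scavenger, while the 7- and 7''-methyl ethers, the diaryl ether and both stereocentres (no base, low temperature) should stay untouched.

Compound list
1 | 2,6-dimethoxybenzene-1,4-diol | COc1cc(O)cc(OC)c1O | starting material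
2 | 1-(3,6-dihydroxy-2,4-dimethoxyphenyl)ethanone | CC(=O)c1c(O)cc(OC)c(O)c1OC | intermediate
3 | 4-fluorobenzaldehyde | O=Cc1ccc(F)cc1 | starting material
4 | 4-(3-acetyl-4-hydroxy-2,6-dimethoxyphenoxy)benzaldehyde | CC(=O)c1c(O)cc(OC)c(Oc2ccc(C=O)cc2)c1OC | intermediate
5 | 4-{3-[(E)-3-(dimethylamino)prop-2-enoyl]-4-hydroxy-2,6-dimethoxyphenoxy}benzaldehyde (enaminone) | CN(C)/C=C/C(=O)c1c(O)cc(OC)c(Oc2ccc(C=O)cc2)c1OC | intermediate
6 | 4-[(5,7-dimethoxy-4-oxo-4H-chromen-6-yl)oxy]benzaldehyde | O=Cc1ccc(Oc2c(OC)cc3occc(=O)c3c2OC)cc1 | intermediate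
7 | ethyl diazoacetate | CCOC(=O)C=[N+]=[N-] | starting material
8 | ethyl 3-{4-[(5,7-dimethoxy-4-oxo-4H-chromen-6-yl)oxy]phenyl}-3-oxopropanoate | CCOC(=O)CC(=O)c1ccc(Oc2c(OC)cc3occc(=O)c3c2OC)cc1 | intermediate
9 | ethyl (3S)-3-{4-[(5,7-dimethoxy-4-oxo-4H-chromen-6-yl)oxy]phenyl}-3-hydroxypropanoate | O[C@H](c1ccc(Oc2c(OC)cc3occc(=O)c3c2OC)cc1)CC(=O)OCC | intermediate
10 | 3,5-dimethoxyphenol | COc1cc(O)cc(OC)c1 | starting material
11 | 2-bromo-3,5-dimethoxyphenol | COc1cc(OC)c(Br)c(O)c1 | intermediate
12 | (2-bromo-3,5-dimethoxyphenoxy)trimethylsilane (silyl ether) | COc1cc(OC)c(Br)c(O[Si](C)(C)C)c1 | intermediate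
13 | lithium 3,5-dimethoxy-2-(trimethylsilyl)phenoxide | COc1cc(OC)c([Si](C)(C)C)c([O-])c1.[Li+] | intermediate
14 | 3,5-dimethoxy-2-(trimethylsilyl)phenyl trifluoromethanesulfonate | COc1cc(OC)c([Si](C)(C)C)c(OS(=O)(=O)C(F)(F)F)c1 | intermediate
15 | 3,5-dimethoxybenzyne (aryne) | COC1=CC(OC)=CC#C1 | intermediate
16 | caesium 2-{[(1S)-3-ethoxy-3-oxo-1-{4-[(5,7-dimethoxy-4-oxo-4H-chromen-6-yl)oxy]phenyl}propyl]oxy}-4,6-dimethoxybenzen-1-ide (aryl caesium adduct) | COc1cc(OC)[c-]c(c1)O[C@H](c1ccc(Oc2c(OC)cc3occc(=O)c3c2OC)cc1)CC(=O)OCC.[Cs+] | intermediate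
17 | (2S)-2-{4-[(5,7-dimethoxy-4-oxo-4H-chromen-6-yl)oxy]phenyl}-5,7-dimethoxy-2,3-dihydro-4H-chromen-4-one | COc1cc(OC)c2c(c1)O[C@H](c1ccc(Oc3c(OC)cc4occc(=O)c4c3OC)cc1)CC2=O | intermediate
18 | [4-(benzyloxy)phenyl]boronic acid | OB(O)c1ccc(OCc2ccccc2)cc1 | starting material
19 | (2S)-2-[4-(benzyloxy)phenyl]-6-{4-[(2S)-5,7-dimethoxy-4-oxo-3,4-dihydro-2H-chromen-2-yl]phenoxy}-5,7-dimethoxy-2,3-dihydro-4H-chromen-4-one | COc1cc(OC)c2c(c1)O[C@H](c1ccc(Oc3c(OC)cc4c(c3OC)C(=O)C[C@@H](c3ccc(OCc5ccccc5)cc3)O4)cc1)CC2=O | intermediate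
20 | 7,7''-di-O-methyltetrahydrohinokiflavone, (2S)-5-hydroxy-6-{4-[(2S)-5-hydroxy-7-methoxy-4-oxo-3,4-dihydro-2H-chromen-2-yl]phenoxy}-2-(4-hydroxyphenyl)-7-methoxy-2,3-dihydro-4H-chromen-4-one | COc1cc(O)c2c(c1)O[C@H](c1ccc(Oc3c(OC)cc4c(c3O)C(=O)C[C@@H](c3ccc(O)cc3)O4)cc1)CC2=O | target

Total step count: 10. Longest linear sequence: 8 steps (steps 1 to 5, then 8, 9 and 10, from compound 1).

Steps most likely to fail

Step 8. The aryl anion may be protonated before it reaches the ester, so that only O-arylation occurs. The hydroxy ester may undergo retro-aldol cleavage or dehydration under fluoride, or reversible opening of the new pyranone ring may erode C2. The fallback builds the same ring by two classical bond formations without an aryne and sets out from 8. Hydrogenation of 8 with RuCl2[(S)-BINAP] would give ethyl (3R)-3-{4-[(5,7-dimethoxy-4-oxo-4H-chromen-6-yl)oxy]phenyl}-3-hydroxypropanoate F1. Mitsunobu etherification of F1 with 3,5-dimethoxyphenol 10 (PPh3, diisopropyl azodicarboxylate, THF, 0 °C) should proceed with inversion to the (3S)-aryl ether ester F2. Neutral ester cleavage with Me3SnOH (1,2-dichloroethane, 80 °C), chosen to avoid β-elimination of the aryloxide, would give the (3S)-acid F3. Intramolecular Friedel–Crafts acylation (trifluoroacetic anhydride, CH2Cl2, 0 °C) at the position ortho to the ether oxygen, both such positions being equivalent, returns to the route at 17.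

Step 9. Carbometalation of the electron-rich, peri-substituted chromone may be slow, the boronic acid may protodeboronate, or the rhodium enolate may undergo β-oxygen elimination with ring-opening and loss of stereocontrol. The fallback replaces the protic boron-based cycle by an aprotic organozinc addition with trapping of the enolate and sets out from 17. [4-(Benzyloxy)phenyl]zinc chloride F4 would be made from commercial 4-(benzyloxy)phenylmagnesium bromide and ZnCl2. It would be added to 17 with [RhCl((S)-BINAP)]2 and Me3SiCl in THF at 20 °C to give the (2''S)-configured trimethylsilyl enol ether F5, which cannot ring-open. Mild hydrolysis (1 M HCl, THF, 0 °C) returns to the route at 19.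

Step 10. The Lewis acid may open the pyranone rings through the benzylic C2–O bonds (erosion of both stereocentres), the benzyl cation may alkylate ring A, or a 7-methyl ether may also be cleaved. The fallback separates the two deprotections, sets out from 19 and avoids any benzyl cation. Hydrogenolysis (H2, Pd(OH)2/C, EtOAc, rt) would give the phenol (2S)-6-{4-[(2S)-5,7-dimethoxy-4-oxo-3,4-dihydro-2H-chromen-2-yl]phenoxy}-2-(4-hydroxyphenyl)-5,7-dimethoxy-2,3-dihydro-4H-chromen-4-one F6. Chelation-assisted demethylation of the two peri methoxy groups of F6 with MgI2·OEt2 (toluene/Et2O, 60 °C) returns to the route at 20.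

Further compounds
F1 | step 8 | ethyl (3R)-3-{4-[(5,7-dimethoxy-4-oxo-4H-chromen-6-yl)oxy]phenyl}-3-hydroxypropanoate | O[C@@H](c1ccc(Oc2c(OC)cc3occc(=O)c3c2OC)cc1)CC(=O)OCC
F2 | step 8 | ethyl (3S)-3-(3,5-dimethoxyphenoxy)-3-{4-[(5,7-dimethoxy-4-oxo-4H-chromen-6-yl)oxy]phenyl}propanoate | COc1cc(OC)cc(c1)O[C@H](c1ccc(Oc2c(OC)cc3occc(=O)c3c2OC)cc1)CC(=O)OCC
F3 | step 8 | (3S)-3-(3,5-dimethoxyphenoxy)-3-{4-[(5,7-dimethoxy-4-oxo-4H-chromen-6-yl)oxy]phenyl}propanoic acid | COc1cc(OC)cc(c1)O[C@H](c1ccc(Oc2c(OC)cc3occc(=O)c3c2OC)cc1)CC(=O)O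
F4 | step 9 | [4-(benzyloxy)phenyl]zinc chloride | Cl[Zn]c1ccc(OCc2ccccc2)cc1
F5 | step 9 | (2S)-2-{4-[((2S)-2-[4-(benzyloxy)phenyl]-5,7-dimethoxy-4-[(trimethylsilyl)oxy]-2H-chromen-6-yl)oxy]phenyl}-5,7-dimethoxy-2,3-dihydro-4H-chromen-4-one | COc1cc(OC)c2c(c1)O[C@H](c1ccc(Oc3c(OC)cc4c(c3OC)C(O[Si](C)(C)C)=C[C@@H](c3ccc(OCc5ccccc5)cc3)O4)cc1)CC2=O
F6 | step 10 | (2S)-6-{4-[(2S)-5,7-dimethoxy-4-oxo-3,4-dihydro-2H-chromen-2-yl]phenoxy}-2-(4-hydroxyphenyl)-5,7-dimethoxy-2,3-dihydro-4H-chromen-4-one | COc1cc(OC)c2c(c1)O[C@H](c1ccc(Oc3c(OC)cc4c(c3OC)C(=O)C[C@@H](c3ccc(O)cc3)O4)cc1)CC2=O
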